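The route rests on disconnecting the dihydrofuran ring that shares no atom with the seven-membered ring: its O1–C2 bond (C2 bears the 4-hydroxyphenyl group) and its C3–C3a bond (C3 bears the 3,5-dihydroxyphenyl group). Both are made in one biomimetic oxidative [3+2] coupling, which grafts the alkene of a 4-hydroxystilbene onto the free phenol oxygen and the neighbouring arene C–H of the central benzene ring through a p-quinone methide, and sets both new stereocentres. The precursor is an enantiopure tetracyclic phenol (trans-dihydrobenzofuran fused to a dibenzo-cycloheptane), built by enantioselective carbene C–H insertion, Heck coupling and cationic seven-ring closure, with all other phenols as methyl ethers.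

Key step: step 9

Assumption: Rh2(R-PTAD)4 (dirhodium tetrakis[(R)-(1-adamantyl)(N-phthalimido)acetate]) is taken as the catalyst antipode that gives (3R)-8; if the sense proves opposite, Rh2(S-PTAD)4 is used and nothing else changes.

Locants in the names: dihydrobenzofuran O-1, C-2 (oxygen-bearing), C-3; "central ring" is the benzene ring that carries both ring oxygens.

Step 1
Reactants: 1 5-bromoresorcinol; 2 3,5-dimethoxybenzoic acid
Product: 3 (2-bromo-4,6-dihydroxyphenyl)(3,5-dimethoxyphenyl)methanone
Conditions: BF3·OEt2 (as solvent), 90 °C; then aq NaOAc, 60 °C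
Reagents that add atoms: none
Why: Friedel–Crafts (Nencki-type) acylation of a resorcinol by a carboxylic acid activated with BF3 should place the aroyl group para to one hydroxyl and ortho to the other, next to bromine, as with orcinol, and the hydrogen-bonded ortho-hydroxy ketone is deactivated toward a second acylation.

Step 2
Reactants: 3 (2-bromo-4,6-dihydroxyphenyl)(3,5-dimethoxyphenyl)methanone; 4 4-methoxybenzyl chloride (2.4 equiv in total)
Product: 5 {2-bromo-4,6-bis[(4-methoxybenzyl)oxy]phenyl}(3,5-dimethoxyphenyl)methanone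
Conditions: K2CO3 (3 equiv), n-Bu4NI (5 mol %), DMF, 70 °C
Reagents that add atoms: 4-methoxybenzyl chloride (the second equivalent of 4), COc1ccc(CCl)cc1
Why: Twofold Williamson etherification, one molecule of 4 per phenol (the hydrogen-bonded ortho one needs warm DMF), installs in one operation the benzylic ether whose CH2 becomes C-2 of the dihydrobenzofuran and an acid-labile protecting group on the para oxygen.

Step 3
Reactants: 5 {2-bromo-4,6-bis[(4-methoxybenzyl)oxy]phenyl}(3,5-dimethoxyphenyl)methanone
Product: 6 hydrazone of ketone 5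
Conditions: N2H4·H2O (10 equiv), AcOH (10 mol %), EtOH, 80 °C (sealed tube)
Reagents that add atoms: hydrazine (used as the hydrate), NN
Why: Acid-catalysed condensation of the non-enolisable diaryl ketone with excess hydrazine (the excess suppresses the azine) gives the free hydrazone, the precursor of the diazo compound, and forms no stereocentre.

Step 4
Reactants: 6 hydrazone of ketone 5
Product: 8 (2S,3R)-4-bromo-3-(3,5-dimethoxyphenyl)-6-[(4-methoxybenzyl)oxy]-2-(4-methoxyphenyl)-2,3-dihydro-1-benzofuran (cis), via diaryldiazomethane 7 (not isolated)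
Conditions: MnO2 (8 equiv), CH2Cl2, 0 °C, filtered; then Rh2(R-PTAD)4 (1 mol %), CH2Cl2, −20 → 0 °C
Reagents that add atoms: none
Why: MnO2 dehydrogenates the hydrazone to the diaryldiazomethane and Rh2(R-PTAD)4 turns it into a donor/donor carbene that inserts into the activated benzylic ether C–H bond five atoms away (enantioselective intramolecular C–H insertion), the catalyst setting C-3 as R and the insertion giving the 2,3-cis isomer.

Step 5
Reactants: 8 (2S,3R)-4-bromo-3-(3,5-dimethoxyphenyl)-6-[(4-methoxybenzyl)oxy]-2-(4-methoxyphenyl)-2,3-dihydro-1-benzofuran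
Product: 10 (2R,3R)-4-bromo-3-(3,5-dimethoxyphenyl)-2-(4-methoxyphenyl)-2,3-dihydro-1-benzofuran-6-ol (trans), via cis-phenol 9 (not isolated)
Conditions: CF3CO2H–CH2Cl2 (1:4), pentamethylbenzene (5 equiv), 0 °C → rt
Reagents that add atoms: none
Why: CF3CO2H cleaves the aryl 4-methoxybenzyl ether (cation trapped by pentamethylbenzene) and reversibly ionises the ring C2–O bond to the 4-methoxybenzylic cation, whose reclosure by the phenol oxygen should give the thermodynamically preferred 2,3-trans isomer (C-2 becomes R, C-3 is untouched) in an acid-mediated deprotection–epimerisation.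

Step 6
Reactants: 11 2,4-dimethoxybenzaldehyde
Product: 12 2,4-dimethoxystyrene
Conditions: Ph3PCH3Br, KOt-Bu, THF, 0 °C → rt
Reagents that add atoms: methyltriphenylphosphonium bromide, C[P+](c1ccccc1)(c1ccccc1)c1ccccc1.[Br-]
Why: Wittig methylenation of the aldehyde gives the styrene for the Heck coupling and forms no stereocentre.

Step 7
Reactants: 10 (2R,3R)-4-bromo-3-(3,5-dimethoxyphenyl)-2-(4-methoxyphenyl)-2,3-dihydro-1-benzofuran-6-ol; 12 2,4-dimethoxystyrene
Product: 13 (2R,3R)-3-(3,5-dimethoxyphenyl)-4-[(E)-2-(2,4-dimethoxyphenyl)ethenyl]-2-(4-methoxyphenyl)-2,3-dihydro-1-benzofuran-6-ol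
Conditions: Pd2(dba)3 (2.5 mol %), [(t-Bu)3PH]BF4 (10 mol %), Cy2NMe (2.5 equiv), 1,4-dioxane, 90 °C
Reagents that add atoms: none
Why: Mizoroki–Heck coupling of the hindered, electron-rich aryl bromide under bulky-phosphine conditions tolerates the free phenol and should give the E-stilbene by syn-insertion and syn-β-hydride elimination without touching the stereocentres.

Step 8
Reactants: 13 (2R,3R)-3-(3,5-dimethoxyphenyl)-4-[(E)-2-(2,4-dimethoxyphenyl)ethenyl]-2-(4-methoxyphenyl)-2,3-dihydro-1-benzofuran-6-ol
Product: 14 seven-membered-ring phenol (pentamethyl ether; dihydrobenzofuran C-2 R and C-3 R trans; new methine R with its 2,4-dimethoxyphenyl group syn to H-3)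
Conditions: CF3CO2H (5 equiv), CH2Cl2 (0.01 M), −20 → 0 °C
Reagents that add atoms: none
Why: Protonation of the alkene at the carbon attached to the benzofuran gives the 2,4-dimethoxybenzylic cation, which the activated ortho carbon of the 3,5-dimethoxyphenyl ring traps in an intramolecular Friedel–Crafts alkylation that closes the seven-membered ring, the new methine (R) being set by the adjacent C-3 centre because the aryl group should take the pseudo-axial position syn to H-3 and away from the neighbouring methoxy group, as in the acid-mediated cyclisation of ε-viniferin-type stilbenes to ampelopsin-B-type cores.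

Step 9
Reactants: 14 seven-membered-ring phenol; 15 pterostilbene [(E)-4-(3,5-dimethoxystyryl)phenol]
Product: 17 heptamethyl ether of the target carrying a free 4-hydroxyphenyl group (all five stereocentres R), via p-quinone methide 16 (not isolated)
Conditions: FeCl3·6H2O (2.2 equiv), MeOH–CH2Cl2 (3:1), 0 °C → rt; 15 (1.5 equiv) added over 4 h
Reagents that add atoms: none
Why: Trivalent iron oxidises both phenols by one electron; the phenoxyl radical of 15, with spin at the alkene carbon that bears the 3,5-dimethoxyphenyl ring, bonds to the ortho carbon of the phenoxyl radical of 14 that lies para to the dihydrofuran oxygen, tautomerisation restores the arene and leaves p-quinone methide 16, and the phenol oxygen then adds to its exocyclic carbon. The closest known reaction type is the biomimetic oxidative coupling of resveratrol to ε-viniferin with FeCl3·6H2O in methanol and the oxidative cross-coupling of stilbene dimers with resveratrol. The one ring formed, the dihydrofuran, closes by 5-exo-trig oxa-conjugate (1,6-) addition. C-3 of the new ring is fixed in the C–C bond formation under substrate control: the puckered seven-membered ring tilts the adjacent CH2 and the bridging dimethoxybenzene ring toward one face of the central ring, so the stilbene aryl group should go to the other face (R), a bias expected to be moderate; C-2 is fixed in the ring closure, trans to the C-3 aryl group (R), which is the kinetic and the thermodynamic outcome. The step needs cross- over homo-coupling and the correct ortho carbon: slow addition of 15, whose methyl ethers keep its own resorcinol ring from closing a ring, the single oxidisable phenol of 14, and the known preference of resorcinol-type rings to couple at the carbon para to the second oxygen and not between the two oxygens should secure them.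

Step 10
Reactants: 17 heptamethyl ether of the target
Product: 18 target CNP0154047.1
Conditions: BBr3 (14 equiv), CH2Cl2, −78 → 0 °C; then H2O
Reagents that add atoms: none
Why: BBr3 cleaves all seven aryl methyl ethers by Lewis-acid-assisted SN2 demethylation, and the benzylic C–O bonds of the two dihydrobenzofurans, if ionised, should reclose to the trans isomers already present, so no stereocentre is lost.

Compound list
1 | 5-bromoresorcinol (5-bromobenzene-1,3-diol) | Oc1cc(O)cc(Br)c1 | starting material
2 | 3,5-dimethoxybenzoic acid | COc1cc(OC)cc(C(=O)O)c1 | starting material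
3 | (2-bromo-4,6-dihydroxyphenyl)(3,5-dimethoxyphenyl)methanone | O=C(c1cc(OC)cc(OC)c1)c1c(O)cc(O)cc1Br | intermediate
4 | 4-methoxybenzyl chloride | COc1ccc(CCl)cc1 | starting material
5 | {2-bromo-4,6-bis[(4-methoxybenzyl)oxy]phenyl}(3,5-dimethoxyphenyl)methanone | O=C(c1cc(OC)cc(OC)c1)c1c(OCc2ccc(OC)cc2)cc(OCc2ccc(OC)cc2)cc1Br | intermediate
6 | hydrazone of ketone 5 (C=N geometry not defined) | NN=C(c1cc(OC)cc(OC)c1)c1c(OCc2ccc(OC)cc2)cc(OCc2ccc(OC)cc2)cc1Br | intermediate
7 | diaryldiazomethane from 6 (not isolated) | [N-]=[N+]=C(c1cc(OC)cc(OC)c1)c1c(OCc2ccc(OC)cc2)cc(OCc2ccc(OC)cc2)cc1Br | intermediate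
8 | (2S,3R)-4-bromo-3-(3,5-dimethoxyphenyl)-6-[(4-methoxybenzyl)oxy]-2-(4-methoxyphenyl)-2,3-dihydro-1-benzofuran (cis) | Brc1cc(OCc2ccc(OC)cc2)cc2c1[C@@H](c1cc(OC)cc(OC)c1)[C@@H](c1ccc(OC)cc1)O2 | intermediate
9 | (2S,3R)-4-bromo-3-(3,5-dimethoxyphenyl)-2-(4-methoxyphenyl)-2,3-dihydro-1-benzofuran-6-ol (cis-phenol, not isolated) | Brc1cc(O)cc2c1[C@@H](c1cc(OC)cc(OC)c1)[C@@H](c1ccc(OC)cc1)O2 | intermediate
10 | (2R,3R)-4-bromo-3-(3,5-dimethoxyphenyl)-2-(4-methoxyphenyl)-2,3-dihydro-1-benzofuran-6-ol (trans) | Brc1cc(O)cc2c1[C@@H](c1cc(OC)cc(OC)c1)[C@H](c1ccc(OC)cc1)O2 | intermediate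
11 | 2,4-dimethoxybenzaldehyde | COc1ccc(C=O)c(OC)c1 | starting material
12 | 2,4-dimethoxystyrene | COc1ccc(C=C)c(OC)c1 | intermediate
13 | (2R,3R)-3-(3,5-dimethoxyphenyl)-4-[(E)-2-(2,4-dimethoxyphenyl)ethenyl]-2-(4-methoxyphenyl)-2,3-dihydro-1-benzofuran-6-ol | COc1ccc(/C=C/c2cc(O)cc3c2[C@@H](c2cc(OC)cc(OC)c2)[C@H](c2ccc(OC)cc2)O3)c(OC)c1 | intermediate
14 | seven-membered-ring phenol: 13 with a bond from the alkene carbon bearing the 2,4-dimethoxyphenyl ring to C-2 of the 3,5-dimethoxyphenyl ring; free OH on the central ring; three stereocentres all R, trans-dihydrobenzofuran, methine aryl syn to H-3 | Oc1cc2c3c(c1)C[C@H](c1ccc(OC)cc1OC)c1c(OC)cc(OC)cc1[C@H]3[C@H](c1ccc(OC)cc1)O2 | intermediate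
15 | pterostilbene, (E)-4-(3,5-dimethoxystyryl)phenol | COc1cc(/C=C/c2ccc(O)cc2)cc(OC)c1 | starting material
16 | p-quinone methide: 14 carrying at the ring carbon ortho to OH (para to the ring oxygen) a CH(3,5-dimethoxyphenyl)–CH= group that ends in a cyclohexa-2,5-dien-4-one (not isolated) | O=C1C=CC(=C[C@H](c2cc(OC)cc(OC)c2)c2c(O)cc3c4c2C[C@H](c2ccc(OC)cc2OC)c2c(OC)cc(OC)cc2[C@H]4[C@H](c2ccc(OC)cc2)O3)C=C1 | intermediate
17 | heptamethyl ether of the target: second trans-dihydrobenzofuran fused to the central ring, 2-(4-hydroxyphenyl) free, all other phenols as methyl ethers; five stereocentres all R | Oc1ccc([C@@H]2Oc3cc4c5c(c3[C@H]2c2cc(OC)cc(OC)c2)C[C@H](c2ccc(OC)cc2OC)c2c(OC)cc(OC)cc2[C@H]5[C@H](c2ccc(OC)cc2)O4)cc1 | intermediate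
18 | CNP0154047.1: central benzene ring fused to two trans-2-(4-hydroxyphenyl)-3-aryl-2,3-dihydrofurans and to the seven-membered ring bearing the 2,4-dihydroxyphenyl group; five stereocentres all R | Oc1ccc([C@@H]2Oc3cc4c5c(c3[C@H]2c2cc(O)cc(O)c2)C[C@H](c2ccc(O)cc2O)c2c(O)cc(O)cc2[C@H]5[C@H](c2ccc(O)cc2)O4)cc1 | target

Total step count: 10. Longest linear sequence: 9 steps (steps 1–5 and 7–10; step 6 is a one-step side branch).

Steps most likely to fail

Step 9. Homo-coupling of 15 may outrun the cross-coupling, the C–C bond may form at the arene carbon between the two oxygens, or the face selectivity at C-3 may be low. The fallback sets out from 14 and comes back at 18, making the two bonds one after the other through a benzofuran. O-Alkylation of 14 with 2-bromo-1-(3,5-dimethoxyphenyl)ethanone (K2CO3, acetone) gives aryloxy ketone F1. Bi(OTf)3-catalysed cyclodehydration (CH2Cl2, 40 °C) should close 3-arylbenzofuran F2 at the carbon para to the ether oxygen. Pd(OAc)2-catalysed C-2 arylation with 4-bromoanisole (PCy3·HBF4, pivalic acid, K2CO3, DMA, 100 °C) gives 2,3-diarylbenzofuran F3. Hydrogenation (H2 under pressure, Pd/C, EtOAc–AcOH) gives cis-dihydrobenzofuran F4, from which the isomer formed on the other face is separated. CF3CO2H in CH2Cl2 epimerises C-2 to trans octamethyl ether F5, and BBr3 as in step 10 gives 18.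

Step 4. The diazo carbon is flanked by two ortho substituents, so azine formation may compete with carbene formation and the insertion may lose enantioselectivity. The fallback sets out from 3 and comes back at 10, making the ring without a carbene. NaBH4 (MeOH, 0 °C) reduces 3 to benzhydrol F6, and 4-methylbenzenesulfinic acid (CH2Cl2, rt) should convert it, by way of the stabilised benzhydryl cation, into sulfone F7. Reagent 4 and dimethyl sulfide give (4-methoxybenzyl)dimethylsulfonium chloride F8. With Cs2CO3 in CH2Cl2, F7 loses sulfinate to the ortho-quinone methide, the ylide of F8 adds to it and the phenoxide displaces dimethyl sulfide ([4+1] annulation). This should give the trans-dihydrobenzofuran as the racemate of 10 and its (2S,3S)-enantiomer F9. Preparative chromatography on a chiral stationary phase isolates 10.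

Step 8. Ionisation of the ring C2–O bond may compete with protonation of the alkene and divert the stilbene into five-membered (indane-type) cyclisation, and the methine may form with low selectivity. The fallback sets out from 10 and comes back at 14, making the cation from an alcohol and not from an alkene. α-Arylation of 1-(2,4-dimethoxyphenyl)ethanone with 10, catalysed by Pd2(dba)3 and XPhos (LiHMDS, toluene, 80 °C), gives ketone F10. NaBH4 gives carbinol F11 as both epimers. Bi(OTf)3 (5 mol %) in CH2Cl2 at −40 °C ionises the dialkoxybenzylic alcohol at a temperature at which the dihydrofuran should stay closed, and the same Friedel–Crafts closure gives 14.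

Further compounds
F1 | step 9 | aryloxy ketone: 14 O-alkylated with CH2C(=O)(3,5-dimethoxyphenyl) | O=C(COc1cc2c3c(c1)C[C@H](c1ccc(OC)cc1OC)c1c(OC)cc(OC)cc1[C@H]3[C@H](c1ccc(OC)cc1)O2)c1cc(OC)cc(OC)c1
F2 | step 9 | 3-(3,5-dimethoxyphenyl)benzofuran fused to the central ring of 14 | c1oc2cc3c4c(c2c1-c1cc(OC)cc(OC)c1)C[C@H](c1ccc(OC)cc1OC)c1c(OC)cc(OC)cc1[C@H]4[C@H](c1ccc(OC)cc1)O3
F3 | step 9 | 2-(4-methoxyphenyl)-3-(3,5-dimethoxyphenyl)benzofuran fused to the central ring of 14 | COc1ccc(-c2oc3cc4c5c(c3c2-c2cc(OC)cc(OC)c2)C[C@H](c2ccc(OC)cc2OC)c2c(OC)cc(OC)cc2[C@H]5[C@H](c2ccc(OC)cc2)O4)cc1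
F4 | step 9 | cis-dihydrobenzofuran from F3 (new ring 2S,3R) | COc1ccc([C@H]2Oc3cc4c5c(c3[C@H]2c2cc(OC)cc(OC)c2)C[C@H](c2ccc(OC)cc2OC)c2c(OC)cc(OC)cc2[C@H]5[C@H](c2ccc(OC)cc2)O4)cc1
F5 | step 9 | octamethyl ether of the target (new ring 2R,3R trans) | COc1ccc([C@@H]2Oc3cc4c5c(c3[C@H]2c2cc(OC)cc(OC)c2)C[C@H](c2ccc(OC)cc2OC)c2c(OC)cc(OC)cc2[C@H]5[C@H](c2ccc(OC)cc2)O4)cc1
F6 | step 4 | (2-bromo-4,6-dihydroxyphenyl)(3,5-dimethoxyphenyl)methanol (racemic) | OC(c1cc(OC)cc(OC)c1)c1c(O)cc(O)cc1Br
F7 | step 4 | 5-bromo-4-[(3,5-dimethoxyphenyl)(4-methylbenzenesulfonyl)methyl]benzene-1,3-diol (racemic sulfone) | Cc1ccc(S(=O)(=O)C(c2cc(OC)cc(OC)c2)c2c(O)cc(O)cc2Br)cc1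
F8 | step 4 | (4-methoxybenzyl)dimethylsulfonium chloride | COc1ccc(C[S+](C)C)cc1.[Cl-]
F9 | step 4 | (2S,3S)-4-bromo-3-(3,5-dimethoxyphenyl)-2-(4-methoxyphenyl)-2,3-dihydro-1-benzofuran-6-ol (enantiomer of 10) | Brc1cc(O)cc2c1[C@H](c1cc(OC)cc(OC)c1)[C@@H](c1ccc(OC)cc1)O2
F10 | step 8 | 2-[(2R,3R)-3-(3,5-dimethoxyphenyl)-6-hydroxy-2-(4-methoxyphenyl)-2,3-dihydro-1-benzofuran-4-yl]-1-(2,4-dimethoxyphenyl)ethanone | COc1ccc(C(=O)Cc2cc(O)cc3c2[C@@H](c2cc(OC)cc(OC)c2)[C@H](c2ccc(OC)cc2)O3)c(OC)c1
F11 | step 8 | carbinol from F10 (both epimers at the carbinol carbon) | COc1ccc(C(O)Cc2cc(O)cc3c2[C@@H](c2cc(OC)cc(OC)c2)[C@H](c2ccc(OC)cc2)O3)c(OC)c1
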